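## Retrosynthetic overview

1. Target ⇒ last-step O-acylation (Steglich) of the (S)-quinone alcohol with 3-methylbut-2-enoic acid, the chemical copy of the acyl transfer that ends the biosynthesis.
2. Quinone ring ⇒ C-1/C-8a bond: the C-3'' aldehyde of a (Z)-1',3''-dioxo geranyl-type chain closes onto the hydroquinone monomethyl ether ring ortho to the phenol (the 3''-oxo-geranylhydroquinone cyclisation, run as a phenoxide aldol), then aromatisation and air oxidation.
3. The keto-enal ⇒ a 2-aryl-4-alkylfuran (a shikonofuran-type C10 unit), opened by singlet oxygen in the same flask.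
4. Carbinol centre ⇒ Brown allylboration of a 5-arylfuran-3-carbaldehyde, then cross-metathesis to the prenyl end; aryl–furan bond ⇒ C-5 lithiation of in situ protected furan-3-carbaldehyde and Negishi coupling.
5. Ring order: the benzenoid ring is bought, the bought furan serves only as a masked chain, and the quinone ring is the one ring built (step 5).

Assumption: the stereocentre is read from the SMILES as S (alkannin series); reagents and catalysts carry no compound numbers; (–)-Ipc2B(allyl) is the commercial 1 M pentane solution of the reagent derived from (+)-α-pinene.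

## Route

Step 1
Reactants: 1 3-bromo-4-methoxyphenol
Product: 2 (3-bromo-4-methoxyphenoxy)(tert-butyl)dimethylsilane
Conditions: TBSCl, imidazole, DMF, rt
Reagents that add atoms: tert-butyldimethylsilyl chloride, CC(C)(C)[Si](C)(C)Cl
Why: Imidazole-promoted silylation of a phenol (substitution at silicon); the aryl silyl ether survives the organometallic steps and is the fluoride trigger of step 5.

Step 2
Reactants: 3 furan-3-carbaldehyde; 2 (3-bromo-4-methoxyphenoxy)(tert-butyl)dimethylsilane
Product: 8 5-{5-[(tert-butyldimethylsilyl)oxy]-2-methoxyphenyl}furan-3-carbaldehyde, via amino alkoxide 4 (not isolated), via lithiated alkoxide 5 (not isolated), via furylzinc chloride 6 (not isolated), via coupled alkoxide 7 (not isolated)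
Conditions: morpholine, n-BuLi, THF, –78 °C; 3; sec-BuLi, –78 °C; ZnCl2, –78 → 0 °C; 2, Pd2(dba)3 (2 mol %), SPhos (8 mol %), 50 °C; aq. NH4Cl
Reagents that add atoms: none
Why: Lithium morpholide adds to the aldehyde to give a bulky α-amino alkoxide that shields C-2 and C-4, so sec-BuLi deprotonates the remote α-position C-5 (in situ protection/directed lithiation known for 2,4-disubstituted furans), and Li→Zn exchange followed by Negishi coupling forms the aryl–furan bond, the aldehyde returning on aqueous work-up.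

Step 3
Reactants: 8 5-{5-[(tert-butyldimethylsilyl)oxy]-2-methoxyphenyl}furan-3-carbaldehyde
Product: 10 (1S)-1-(5-{5-[(tert-butyldimethylsilyl)oxy]-2-methoxyphenyl}furan-3-yl)but-3-en-1-ol, via borinate ester 9 (not isolated)
Conditions: (–)-Ipc2B(allyl) (1 M in pentane), Et2O, –78 °C; pH 7 buffer (KH2PO4/Na2HPO4), 30% H2O2, MeOH, 0 °C → rt
Reagents that add atoms: (–)-B-allyldiisopinocampheylborane, C=CCB([C@@H]1C[C@@H]2C[C@H]([C@H]1C)C2(C)C)[C@@H]1C[C@@H]2C[C@H]([C@H]1C)C2(C)C
Why: Brown asymmetric allylboration through a chair Zimmerman–Traxler transition state; the reagent from (+)-α-pinene adds allyl to the Si face of aryl-type aldehydes (benzaldehyde gives the S alcohol), which sets the S carbinol centre here (priorities O > furyl > CH2 > H).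

Step 4
Reactants: 10 (1S)-1-(5-{5-[(tert-butyldimethylsilyl)oxy]-2-methoxyphenyl}furan-3-yl)but-3-en-1-ol
Product: 11 (1S)-1-(5-{5-[(tert-butyldimethylsilyl)oxy]-2-methoxyphenyl}furan-3-yl)-4-methylpent-3-en-1-ol
Conditions: 2-methyl-2-butene (excess), second-generation Grubbs catalyst RuCl2(=CHPh)(PCy3)(H2IMes) (5 mol %), CH2Cl2, 40 °C
Reagents that add atoms: 2-methyl-2-butene, CC=C(C)C
Why: Olefin cross-metathesis of the terminal alkene with excess 2-methyl-2-butene turns the allyl end into the prenyl end with loss of propene and leaves the carbinol centre untouched.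

Step 5
Reactants: 11 (1S)-1-(5-{5-[(tert-butyldimethylsilyl)oxy]-2-methoxyphenyl}furan-3-yl)-4-methylpent-3-en-1-ol
Product: 17 8-hydroxy-2-[(1S)-1-hydroxy-4-methylpent-3-en-1-yl]-5-methoxynaphthalene-1,4-dione, via furan endoperoxide 12 (not isolated), via silyl keto-enal 13 (not isolated), via phenoxide keto-enal 14 (not isolated), via hydroxynaphthalenone 15 (not isolated), via naphthalenetriol 16 (not isolated)
Conditions: O2, hν (visible), tetraphenylporphyrin (1 mol %), CH2Cl2, –78 °C; Me2S, –78 → 0 °C; evaporate, THF; TBAF (1.1 equiv), –78 → –20 °C, Ar; AcOH; O2 (air), rt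
Reagents that add atoms: dioxygen, O=O
Why: Proposed new method: singlet oxygen adds [4+2] to the furan much faster than it ene-reacts with the prenyl alkene and Me2S reduces the endoperoxide to the (Z)-4-oxo-enal (known furan unmasking), whose ring-derived Z geometry holds the C-3'' aldehyde next to the arene carbon ortho to the silyloxy group; fluoride then frees a phenoxide, an aromatic enolate, whose ortho carbon adds to the aldehyde in a 6-exo-trig aldol (the 5-endo-trig Michael mode is disfavoured and para attack at the methoxy-bearing carbon is reversible), the 4-hydroxynaphthalenone tautomerises to the naphthalenetriol and O2 oxidises it to the quinone, the carbinol centre being a spectator that carries no leaving group; closest known reaction types are the base-mediated ortho-hydroxyalkylation of phenoxides by aldehydes (Lederer–Manasse, Casiraghi), the intramolecular aldol trapping of furan-derived cis-enediones and the air oxidation of leuco-naphthoquinones.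

Step 6
Reactants: 17 8-hydroxy-2-[(1S)-1-hydroxy-4-methylpent-3-en-1-yl]-5-methoxynaphthalene-1,4-dione
Product: 18 (1S)-1-(8-hydroxy-5-methoxy-1,4-dioxo-1,4-dihydronaphthalen-2-yl)-4-methylpent-3-en-1-yl 3-methylbut-2-enoate
Conditions: 3-methylbut-2-enoic acid, DCC, DMAP (cat.), CH2Cl2, 0 °C → rt
Reagents that add atoms: 3-methylbut-2-enoic acid, CC(C)=CC(=O)O
Why: Steglich esterification acylates only the side-chain secondary alcohol because the C-8 phenol is locked in a hydrogen bond to the C-1 carbonyl (the standard way to acyl-shikonins and acyl-alkannins), and the acyl–oxygen bond formation retains the S configuration.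

## Compound list

1 | 3-bromo-4-methoxyphenol | COc1ccc(O)cc1Br | starting material
2 | (3-bromo-4-methoxyphenoxy)(tert-butyl)dimethylsilane | COc1ccc(O[Si](C)(C)C(C)(C)C)cc1Br | intermediate
3 | furan-3-carbaldehyde | O=Cc1ccoc1 | starting material
4 | lithium (furan-3-yl)(morpholin-4-yl)methanolate (racemic) | [Li]OC(c1ccoc1)N1CCOCC1 | intermediate
5 | lithium (5-lithiofuran-3-yl)(morpholin-4-yl)methanolate | [Li]OC(c1coc([Li])c1)N1CCOCC1 | intermediate
6 | lithium [5-(chlorozincio)furan-3-yl](morpholin-4-yl)methanolate | [Li]OC(c1coc([Zn]Cl)c1)N1CCOCC1 | intermediate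
7 | lithium (5-{5-[(tert-butyldimethylsilyl)oxy]-2-methoxyphenyl}furan-3-yl)(morpholin-4-yl)methanolate | [Li]OC(c1coc(-c2cc(O[Si](C)(C)C(C)(C)C)ccc2OC)c1)N1CCOCC1 | intermediate
8 | 5-{5-[(tert-butyldimethylsilyl)oxy]-2-methoxyphenyl}furan-3-carbaldehyde | O=Cc1coc(-c2cc(O[Si](C)(C)C(C)(C)C)ccc2OC)c1 | intermediate
9 | (1S)-1-(5-{5-[(tert-butyldimethylsilyl)oxy]-2-methoxyphenyl}furan-3-yl)but-3-en-1-yl bis(isopinocampheyl)borinate | C=CC[C@H](OB([C@@H]1C[C@@H]2C[C@H]([C@H]1C)C2(C)C)[C@@H]1C[C@@H]2C[C@H]([C@H]1C)C2(C)C)c1coc(-c2cc(O[Si](C)(C)C(C)(C)C)ccc2OC)c1 | intermediate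
10 | (1S)-1-(5-{5-[(tert-butyldimethylsilyl)oxy]-2-methoxyphenyl}furan-3-yl)but-3-en-1-ol | C=CC[C@H](O)c1coc(-c2cc(O[Si](C)(C)C(C)(C)C)ccc2OC)c1 | intermediate
11 | (1S)-1-(5-{5-[(tert-butyldimethylsilyl)oxy]-2-methoxyphenyl}furan-3-yl)-4-methylpent-3-en-1-ol | CC(C)=CC[C@H](O)c1coc(-c2cc(O[Si](C)(C)C(C)(C)C)ccc2OC)c1 | intermediate
12 | (1S)-1-(1-{5-[(tert-butyldimethylsilyl)oxy]-2-methoxyphenyl}-2,3,7-trioxabicyclo[2.2.1]hept-5-en-5-yl)-4-methylpent-3-en-1-ol (both bridgehead diastereomers) | CC(C)=CC[C@H](O)C1=CC2(c3cc(O[Si](C)(C)C(C)(C)C)ccc3OC)OOC1O2 | intermediate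
13 | (2Z)-4-{5-[(tert-butyldimethylsilyl)oxy]-2-methoxyphenyl}-2-[(1S)-1-hydroxy-4-methylpent-3-en-1-yl]-4-oxobut-2-enal | CC(C)=CC[C@H](O)/C(C=O)=C/C(=O)c1cc(O[Si](C)(C)C(C)(C)C)ccc1OC | intermediate
14 | tetrabutylammonium 3-[(2Z,4S)-3-formyl-4-hydroxy-7-methylocta-2,6-dienoyl]-4-methoxyphenolate | CC(C)=CC[C@H](O)/C(C=O)=C/C(=O)c1cc([O-])ccc1OC.CCCC[N+](CCCC)(CCCC)CCCC | intermediate
15 | 4,5-dihydroxy-3-[(1S)-1-hydroxy-4-methylpent-3-en-1-yl]-8-methoxynaphthalen-1(4H)-one (both C-4 epimers) | CC(C)=CC[C@H](O)C1=CC(=O)c2c(OC)ccc(O)c2C1O | intermediate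
16 | 2-[(1S)-1-hydroxy-4-methylpent-3-en-1-yl]-5-methoxynaphthalene-1,4,8-triol | CC(C)=CC[C@H](O)c1cc(O)c2c(OC)ccc(O)c2c1O | intermediate
17 | 8-hydroxy-2-[(1S)-1-hydroxy-4-methylpent-3-en-1-yl]-5-methoxynaphthalene-1,4-dione | COc1ccc(O)c2c1C(=O)C=C([C@H](CC=C(C)C)O)C2=O | intermediate
18 | (1S)-1-(8-hydroxy-5-methoxy-1,4-dioxo-1,4-dihydronaphthalen-2-yl)-4-methylpent-3-en-1-yl 3-methylbut-2-enoate | COc1ccc(O)c2c1C(=O)C=C([C@H](CC=C(C)C)OC(=O)C=C(C)C)C2=O | target

## Step count and risks

Total step count: 6.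
Longest linear sequence: 6 steps (1 → 2 → 8 → 10 → 11 → 17 → 18); 5 steps from furan-3-carbaldehyde 3.

Steps most likely to fail:

**Step 5 (unmasking, ring closure and oxidation in one flask).** The keto-enal 13 may lose its Z geometry, the phenoxide may oligomerise by intermolecular conjugate addition, or the naphthalenetriol 16 may lose the benzylic oxygen before it is oxidised. The fallback closes the ring at the acid level and puts the ester on first. It sets out from 11: Steglich esterification (3-methylbut-2-enoic acid, DCC, DMAP, CH2Cl2) gives the furan ester F1. Photooxygenation (O2, hν, tetraphenylporphyrin, CH2Cl2, –78 °C) gives its endoperoxide F2. With i-Pr2NEt this undergoes Kornblum–DeLaMare fragmentation (loss of the bridgehead proton at the former furan C-5) to the 5-aryl-5-hydroxybutenolide F3, the ring tautomer of the (Z)-3-aroylacrylic acid. TFAA in CH2Cl2 at 0 °C forms the mixed anhydride, and intramolecular Friedel–Crafts acylation ortho to the silyloxy group (the classical aroylacrylic acid to naphthoquinone closure) gives the silyl ether of the target F4 directly at the quinone level, with no hydroquinone stage. HF·pyridine in THF removes the silyl group and the sequence comes back to the route at 18, so step 6 is not needed.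

**Step 2 (C-5 lithiation and Negishi coupling in one flask).** Lithiation may occur partly at C-2, or the hindered furylzinc may couple poorly. The fallback takes the 2,4-pattern from a furan whose substitution was fixed by electrophilic bromination. It sets out from 2: Br–Li exchange (n-BuLi, THF, –78 °C) and trapping with 2-isopropoxy-4,4,5,5-tetramethyl-1,3,2-dioxaborolane gives the aryl pinacol boronate F5. Suzuki–Miyaura coupling with commercial methyl 5-bromofuran-3-carboxylate (Pd(OAc)2, SPhos, K3PO4, toluene, 80 °C) gives the methyl 5-arylfuran-3-carboxylate F6. Reduction with i-Bu2AlH (CH2Cl2, –78 °C) gives the furylmethanol F7, and MnO2 (CH2Cl2, rt) brings the sequence back to the route at 8.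

**Step 3 (the only stereocentre-setting step).** The ee may be insufficient with this heteroaryl aldehyde. The fallback re-sets the centre by reagent-controlled ketone reduction instead of C–C bond formation. It sets out from 11 of low ee (carried through step 4): Dess–Martin periodinane with NaHCO3 in CH2Cl2 gives the β,γ-unsaturated furyl ketone F8. Reduction with (–)-Ipc2BCl (THF, –25 °C; diethanolamine work-up) gives the S alcohol, as aryl alkyl ketones do with this reagent (acetophenone gives the S alcohol), and comes back to the route at 11.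

## Further compounds

F1 | step 5 | (1S)-1-(5-{5-[(tert-butyldimethylsilyl)oxy]-2-methoxyphenyl}furan-3-yl)-4-methylpent-3-en-1-yl 3-methylbut-2-enoate | CC(C)=CC[C@H](OC(=O)C=C(C)C)c1coc(-c2cc(O[Si](C)(C)C(C)(C)C)ccc2OC)c1
F2 | step 5 | (1S)-1-(1-{5-[(tert-butyldimethylsilyl)oxy]-2-methoxyphenyl}-2,3,7-trioxabicyclo[2.2.1]hept-5-en-5-yl)-4-methylpent-3-en-1-yl 3-methylbut-2-enoate | CC(C)=CC[C@H](OC(=O)C=C(C)C)C1=CC2(c3cc(O[Si](C)(C)C(C)(C)C)ccc3OC)OOC1O2
F3 | step 5 | (1S)-1-(5-{5-[(tert-butyldimethylsilyl)oxy]-2-methoxyphenyl}-5-hydroxy-2-oxo-2,5-dihydrofuran-3-yl)-4-methylpent-3-en-1-yl 3-methylbut-2-enoate (both C-5 epimers) | CC(C)=CC[C@H](OC(=O)C=C(C)C)C1=CC(O)(c2cc(O[Si](C)(C)C(C)(C)C)ccc2OC)OC1=O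
F4 | step 5 | (1S)-1-{8-[(tert-butyldimethylsilyl)oxy]-5-methoxy-1,4-dioxo-1,4-dihydronaphthalen-2-yl}-4-methylpent-3-en-1-yl 3-methylbut-2-enoate | COc1ccc(O[Si](C)(C)C(C)(C)C)c2c1C(=O)C=C([C@H](CC=C(C)C)OC(=O)C=C(C)C)C2=O
F5 | step 2 | 2-{5-[(tert-butyldimethylsilyl)oxy]-2-methoxyphenyl}-4,4,5,5-tetramethyl-1,3,2-dioxaborolane | COc1ccc(O[Si](C)(C)C(C)(C)C)cc1B1OC(C)(C)C(C)(C)O1
F6 | step 2 | methyl 5-{5-[(tert-butyldimethylsilyl)oxy]-2-methoxyphenyl}furan-3-carboxylate | COC(=O)c1coc(-c2cc(O[Si](C)(C)C(C)(C)C)ccc2OC)c1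
F7 | step 2 | (5-{5-[(tert-butyldimethylsilyl)oxy]-2-methoxyphenyl}furan-3-yl)methanol | OCc1coc(-c2cc(O[Si](C)(C)C(C)(C)C)ccc2OC)c1
F8 | step 3 | 1-(5-{5-[(tert-butyldimethylsilyl)oxy]-2-methoxyphenyl}furan-3-yl)-4-methylpent-3-en-1-one | CC(C)=CCC(=O)c1coc(-c2cc(O[Si](C)(C)C(C)(C)C)ccc2OC)c1
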